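**Retrosynthetic overview**
- Target ⇐ bis-acetonide ⇐ one C15–C12′ bond, made by a thiamine-type (carbene) acyl-anion addition of a seco-aldehyde ester to a 14-O-silyl alkylidene lactone with loss of silanolate.
- Both halves ⇐ one bicyclic C12 aldehyde, made once and used twice: Wittig/Weinreb reduction gives the keto-ester arm; aldol–dehydration with a C4 hydroxy-lactone gives the lactone arm (lactone ring bought intact).
- Decalin ⇐ a single epoxide-initiated, allylsilane-terminated cation–olefin bicyclisation of an unprotected acyclic epoxy diol, the laboratory counterpart of the ent-copalyl cyclisation; ring A then ring B in one cascade, five stereocentres and the exocyclic alkene set together.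
- Acyclic chain ⇐ geranyl chloride + Z-selective olefination/Sharpless epoxidation (C3, C4, C19) + silylpropyne (C7–C9) + Me3SiCH2Cu/oxirane (C17, C11, C12).
- Ring order: rings A and B in the one cascade; no other ring is formed.

Assumption: labdane numbering is used (primed atoms = butenolide-bearing half); each decalin is 3R,4R,5S,9R,10S and the linking carbon is 12′S, as read from the SMILES. "Core" below means the 3,19-O-isopropylidene decalin attached through C9.

Step 1
Reactants: 1 geranyl chloride
Product: 3 (4E)-6-chloro-4-methylhex-4-enal, via ozonide 2 (not isolated)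
Conditions: O3 (1.0 equiv), CH2Cl2, −78 °C; then Me2S, −78 → 0 °C
Reagents that add atoms: ozone, [O-][O+]=O
Why: Chemoselective ozonolysis (Criegee): electrophilic ozone cleaves only the electron-rich terminal alkene because the other is deactivated by the allylic chlorine, and the ozonide is reduced to the aldehyde; no stereocentre forms and the E-alkene is untouched.

Step 2
Reactants: 3 (4E)-6-chloro-4-methylhex-4-enal
Product: 4 methyl (2Z,6E)-8-chloro-2,6-dimethylocta-2,6-dienoate
Conditions: (CF3CH2O)2P(O)CH(Me)CO2Me, KN(SiMe3)2, 18-crown-6, THF, −78 °C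
Reagents that add atoms: methyl 2-[bis(2,2,2-trifluoroethoxy)phosphoryl]propanoate, COC(=O)C(C)P(=O)(OCC(F)(F)F)OCC(F)(F)F
Why: Still–Gennari Z-selective Horner–Wadsworth–Emmons olefination: the electron-poor phosphonate eliminates irreversibly from the kinetic adduct, giving the Z-trisubstituted enoate (ester cis to the chain), the geometry that later makes C19 axial.

Step 3
Reactants: 4 methyl (2Z,6E)-8-chloro-2,6-dimethylocta-2,6-dienoate
Product: 5 (2Z,6E)-8-chloro-2,6-dimethylocta-2,6-dien-1-ol
Conditions: iBu2AlH (2.2 equiv), CH2Cl2, −78 °C; aq. potassium sodium tartrate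
Reagents that add atoms: none
Why: 1,2-Reduction of the conjugated ester by iBu2AlH to the Z-allylic alcohol; the primary allylic chloride and both alkene geometries survive at −78 °C.

Step 4
Reactants: 5 (2Z,6E)-8-chloro-2,6-dimethylocta-2,6-dien-1-ol
Product: 7 (2Z,6E)-2,6-dimethylundeca-2,6-dien-10-yn-1-ol, via silyl alkyne 6 (not isolated)
Conditions: n-BuLi (1.0 equiv, on 5); MeC≡CSiMe3, n-BuLi, TMEDA, THF, −78 → 0 °C; then K2CO3 (cat.), MeOH, 23 °C
Reagents that add atoms: 1-(trimethylsilyl)prop-1-yne, CC#C[Si](C)(C)C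
Why: SN2 alkylation of the silyl-stabilised propargyl-lithium at the primary allylic chloride (the silyl group keeps attack at the propargylic terminus, the lithium alkoxide of 5 is a spectator), then methanolysis of the C(sp)–Si bond; no stereocentre is involved.

Step 5
Reactants: 7 (2Z,6E)-2,6-dimethylundeca-2,6-dien-10-yn-1-ol
Product: 9 (2Z,6E,10Z)-2,6-dimethyl-10-[(trimethylsilyl)methyl]trideca-2,6,10-triene-1,13-diol, via alkenylcopper 8 (not isolated)
Conditions: n-BuLi (1.0 equiv); Me3SiCH2MgCl, CuBr·SMe2, Et2O–Me2S, −25 → 0 °C; then LiC≡CPr, HMPA, oxirane, −40 → −10 °C; aq. NH4Cl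
Reagents that add atoms: (trimethylsilyl)methylmagnesium chloride, C[Si](C)(C)C[Mg]Cl; oxirane, C1CO1
Why: Normant syn-carbocupration of the terminal alkyne (Me3SiCH2 to the internal carbon, copper to the terminal carbon) followed by stereoretentive opening of oxirane by the alkenylcuprate gives the trisubstituted allylsilane with CH2SiMe3 cis to the new CH2CH2OH arm, the geometry needed for an equatorial C9 side chain.

Step 6
Reactants: 9 (2Z,6E,10Z)-2,6-dimethyl-10-[(trimethylsilyl)methyl]trideca-2,6,10-triene-1,13-diol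
Product: 10 (2S,3R)-epoxy diol [(2S,3R)-3-{(3E,7Z)-10-hydroxy-3-methyl-7-[(trimethylsilyl)methyl]deca-3,7-dien-1-yl}-2-methyloxiran-2-yl]methanol
Conditions: Ti(OiPr)4 (20 mol%), L-(+)-diethyl tartrate (24 mol%), tBuOOH, 4 Å sieves, CH2Cl2, −20 °C
Reagents that add atoms: tert-butyl hydroperoxide, CC(C)(C)OO
Why: Katsuki–Sharpless asymmetric epoxidation: the titanium–L-(+)-tartrate complex epoxidises only the allylic-alcohol alkene, on the face that gives the (2S,3R)-epoxide (as for Z-allylic alcohols such as nerol), fixing C3 and, before inversion, C4; the homoallylic alcohol, the other alkenes and the allylsilane do not react.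

Step 7
Reactants: 10 (2S,3R)-epoxy diol
Product: 11 bicyclic triol 2-[(1R,4aS,5R,6R,8aS)-6-hydroxy-5-(hydroxymethyl)-5,8a-dimethyl-2-methylidenedecahydronaphthalen-1-yl]ethan-1-ol
Conditions: MeAlCl2 (3.5 equiv), CH2Cl2, −78 → −30 °C; aq. potassium sodium tartrate
Reagents that add atoms: none
Why: Proposed new method: an epoxide-initiated, allylsilane-terminated cation–olefin bicyclisation run on the unprotected epoxy diol (closest known type: MeAlCl2- or SnCl4-promoted cyclisation of silyl-protected 2,3-epoxy-alcohol polyenes with allylsilane termination); MeAlCl2 first turns both hydroxyls into dichloroaluminium alkoxides (methane loss), the epoxide then opens at the tertiary carbon C4 with inversion while C3–O is retained, and the chain folds chair–chair, so that the E-alkene gives the trans fusion at C5/C10, the Z-CH2O group becomes axial C19, the C3 oxygen is equatorial, the allylsilane geometry gives the equatorial C9 side chain, and loss of silicon fixes the exocyclic C8=C17 alkene.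

Step 8
Reactants: 11 bicyclic triol
Product: 12 3,19-O-isopropylidene alcohol (core–CH2CH2OH)
Conditions: Me2C(OMe)2, PPTS (5 mol%), acetone, 23 °C
Reagents that add atoms: 2,2-dimethoxypropane, COC(C)(C)OC
Why: Acid-catalysed transacetalisation gives the six-membered acetonide of the syn 3,19-diol (as in andrographolide), favoured over any acetal with the remote C12 hydroxyl, which stays free; no stereocentre changes.

Step 9
Reactants: 12 3,19-O-isopropylidene alcohol
Product: 13 C12 aldehyde (core–CH2CHO)
Conditions: TEMPO (10 mol%), PhI(OAc)2 (1.2 equiv), CH2Cl2, 23 °C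
Reagents that add atoms: none
Why: Oxoammonium (TEMPO/PhI(OAc)2) oxidation of the primary alcohol stops at the aldehyde without alkene migration or acetonide loss; C9 is β to the carbonyl and cannot epimerise.

Step 10
Reactants: 13 C12 aldehyde; 14 methyl (triphenylphosphoranylidene)acetate
Product: 16 methyl (2E)-2-{2-[methoxy(methyl)amino]-2-oxoethyl}-4-(core)but-2-enoate, via phosphorus ylide 15 (not isolated)
Conditions: 14 (2.0 equiv), BrCH2C(O)N(OMe)Me (1.0 equiv), toluene, 70 °C; then 13, 100 °C
Reagents that add atoms: 2-bromo-N-methoxy-N-methylacetamide, CON(C)C(=O)CBr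
Why: C-Alkylation/transylidation of the stabilised ylide gives the α-substituted ylide 15, whose Wittig reaction with aldehyde 13 gives the E-trisubstituted enoate (C11 trans to CO2Me) under the usual thermodynamic control of stabilised ylides.

Step 11
Reactants: 16 Weinreb amide enoate
Product: 17 methyl (2E)-2-(2-oxoethyl)-4-(core)but-2-enoate
Conditions: iBu2AlH (1.2 equiv), THF, −78 °C; aq. potassium sodium tartrate, 0 °C
Reagents that add atoms: none
Why: Weinreb-amide reduction: iBu2AlH forms a chelated tetrahedral aluminate that releases the aldehyde only on work-up, while the less electrophilic conjugated methyl ester is untouched at −78 °C; cold neutral work-up keeps the alkene in place.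

Step 12
Reactants: 18 (S)-4-hydroxyoxolan-2-one
Product: 19 (S)-4-[(tert-butyldimethylsilyl)oxy]oxolan-2-one
Conditions: tBuMe2SiCl, imidazole, DMF, 23 °C
Reagents that add atoms: tert-butyl(chloro)dimethylsilane, CC(C)(C)[Si](C)(C)Cl
Why: Silyl-ether formation on the secondary alcohol gives an oxygen substituent that survives enolisation and later serves as the leaving group; the S centre is not touched.

Step 13
Reactants: 19 (S)-4-[(tert-butyldimethylsilyl)oxy]oxolan-2-one; 13 C12 aldehyde
Product: 21 aldol adduct (4S)-4-silyloxy-3-[1-hydroxy-2-(core)ethyl]oxolan-2-one, via lithium enolate 20 (not isolated)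
Conditions: LiN(iPr)2 (1.05 equiv), THF, −78 °C, 20 min; then 13, −78 °C; AcOH quench at −78 °C
Reagents that add atoms: none
Why: Lithium-enolate aldol addition at −78 °C (short enolate lifetime suppresses β-silanolate loss); the new C12 and C13 centres form as a mixture that is erased in the next step.

Step 14
Reactants: 21 aldol adduct
Product: 23 (3E,4S)-4-silyloxy-3-[2-(core)ethylidene]oxolan-2-one (3,19-O-isopropylidene-14-O-TBS-andrographolide), via mesylate 22 (not isolated)
Conditions: MsCl, Et3N, CH2Cl2, 0 °C; then DBU (1.5 equiv), 0 → 23 °C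
Reagents that add atoms: none
Why: Mesylation then E1cB elimination across C12–C13 gives the E-alkylidene lactone, the mesylate leaving far faster than the silyloxy group; C14 (S) is untouched and the alkene geometry does not matter for the next step.

Step 15
Reactants: 17 seco-aldehyde ester; 23 silyl-protected alkylidene lactone
Product: 24 3,19:3′,19′-di-O-isopropylidene derivative of the target
Conditions: aminoindanol-derived N-C6F5 triazolium tetrafluoroborate (20 mol%), iPr2NEt (20 mol%), toluene, 23 °C
Reagents that add atoms: none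
Why: Proposed new method: carbene-catalysed (thiamine-type) Stetter addition–elimination (closest known: intermolecular Stetter reaction, and addition–elimination of nucleophiles at C12 of 14-O-acyl andrographolides); the Breslow intermediate of 17 adds as an acyl anion to C12′ of the s-cis-locked alkylidene lactone, the lactone enolate expels silanolate (E1cB) to give the butenolide and turn the catalyst over, and C12′ is set by the face of attack under control of the chiral triazolium (the antipode giving 12′S is chosen by screen; the minor epimer is removed by chromatography).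

Step 16
Reactants: 24 bis-acetonide
Product: 25 target CNP0330094.1
Conditions: AcOH–H2O (7:3), 23 °C
Reagents that add atoms: none
Why: Mild acid hydrolysis of both acetonides (standard for 3,19-isopropylidene andrographolides) frees the four hydroxyls without touching the exocyclic alkenes, the butenolide, the keto ester or the epimerisable C12′ centre.

**Compound list**
1 | geranyl chloride, (2E)-1-chloro-3,7-dimethylocta-2,6-diene | CC(C)=CCC/C(C)=C/CCl | starting material
2 | 3-[(3E)-5-chloro-3-methylpent-3-en-1-yl]-5,5-dimethyl-1,2,4-trioxolane (not isolated) | CC1(C)OOC(CC/C(C)=C/CCl)O1 | intermediate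
3 | (4E)-6-chloro-4-methylhex-4-enal | O=CCC/C(C)=C/CCl | intermediate
4 | methyl (2Z,6E)-8-chloro-2,6-dimethylocta-2,6-dienoate | COC(=O)/C(C)=C\CC/C(C)=C/CCl | intermediate
5 | (2Z,6E)-8-chloro-2,6-dimethylocta-2,6-dien-1-ol | OC/C(C)=C\CC/C(C)=C/CCl | intermediate
6 | (2Z,6E)-2,6-dimethyl-11-(trimethylsilyl)undeca-2,6-dien-10-yn-1-ol (not isolated) | OC/C(C)=C\CC/C(C)=C/CCC#C[Si](C)(C)C | intermediate
7 | (2Z,6E)-2,6-dimethylundeca-2,6-dien-10-yn-1-ol | OC/C(C)=C\CC/C(C)=C/CCC#C | intermediate
8 | (1Z,5E,9Z)-11-(lithiooxy)-6,10-dimethyl-2-[(trimethylsilyl)methyl]undeca-1,5,9-trien-1-ylcopper (not isolated) | [Li]OC/C(C)=C\CC/C(C)=C/CC/C(C[Si](C)(C)C)=C/[Cu] | intermediate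
9 | (2Z,6E,10Z)-2,6-dimethyl-10-[(trimethylsilyl)methyl]trideca-2,6,10-triene-1,13-diol | OC/C(C)=C\CC/C(C)=C/CC/C(C[Si](C)(C)C)=C/CCO | intermediate
10 | [(2S,3R)-3-{(3E,7Z)-10-hydroxy-3-methyl-7-[(trimethylsilyl)methyl]deca-3,7-dien-1-yl}-2-methyloxiran-2-yl]methanol | OC[C@]1(C)O[C@@H]1CC/C(C)=C/CC/C(C[Si](C)(C)C)=C/CCO | intermediate
11 | 2-[(1R,4aS,5R,6R,8aS)-6-hydroxy-5-(hydroxymethyl)-5,8a-dimethyl-2-methylidenedecahydronaphthalen-1-yl]ethan-1-ol (3R,4R,5S,9R,10S in labdane numbering) | C=C1CC[C@@H]2[C@](C)(CO)[C@H](O)CC[C@@]2(C)[C@@H]1CCO | intermediate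
12 | 3,19-O-isopropylidene acetal of 11 (free C12 alcohol) | C=C1CC[C@@H]2[C@]3(C)COC(C)(C)O[C@@H]3CC[C@@]2(C)[C@@H]1CCO | intermediate
13 | 3,19-O-isopropylidene C12 aldehyde (core–CH2CHO) | C=C1CC[C@@H]2[C@]3(C)COC(C)(C)O[C@@H]3CC[C@@]2(C)[C@@H]1CC=O | intermediate
14 | methyl (triphenyl-λ5-phosphanylidene)acetate | COC(=O)C=P(c1ccccc1)(c1ccccc1)c1ccccc1 | starting material
15 | methyl 4-[methoxy(methyl)amino]-4-oxo-2-(triphenyl-λ5-phosphanylidene)butanoate (not isolated) | COC(=O)C(CC(=O)N(C)OC)=P(c1ccccc1)(c1ccccc1)c1ccccc1 | intermediate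
16 | methyl (2E)-2-{2-[methoxy(methyl)amino]-2-oxoethyl}-4-(core)but-2-enoate | C=C1CC[C@@H]2[C@]3(C)COC(C)(C)O[C@@H]3CC[C@@]2(C)[C@@H]1C/C=C(\CC(=O)N(C)OC)C(=O)OC | intermediate
17 | methyl (2E)-2-(2-oxoethyl)-4-(core)but-2-enoate | C=C1CC[C@@H]2[C@]3(C)COC(C)(C)O[C@@H]3CC[C@@]2(C)[C@@H]1C/C=C(\CC=O)C(=O)OC | intermediate
18 | (S)-4-hydroxyoxolan-2-one, (S)-3-hydroxy-γ-butyrolactone | O=C1C[C@H](O)CO1 | starting material
19 | (S)-4-[(tert-butyldimethylsilyl)oxy]oxolan-2-one | O=C1C[C@H](O[Si](C)(C)C(C)(C)C)CO1 | intermediate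
20 | lithium enolate of 19 (not isolated) | [Li]OC1=C[C@H](O[Si](C)(C)C(C)(C)C)CO1 | intermediate
21 | (4S)-4-[(tert-butyldimethylsilyl)oxy]-3-[1-hydroxy-2-(core)ethyl]oxolan-2-one (mixture at C12, C13) | C=C1CC[C@@H]2[C@]3(C)COC(C)(C)O[C@@H]3CC[C@@]2(C)[C@@H]1CC(O)C1C(=O)OC[C@H]1O[Si](C)(C)C(C)(C)C | intermediate
22 | C12 methanesulfonate of 21 (not isolated) | C=C1CC[C@@H]2[C@]3(C)COC(C)(C)O[C@@H]3CC[C@@]2(C)[C@@H]1CC(OS(C)(=O)=O)C1C(=O)OC[C@H]1O[Si](C)(C)C(C)(C)C | intermediate
23 | (3E,4S)-4-[(tert-butyldimethylsilyl)oxy]-3-[2-(core)ethylidene]oxolan-2-one | C=C1CC[C@@H]2[C@]3(C)COC(C)(C)O[C@@H]3CC[C@@]2(C)[C@@H]1C/C=C1/C(=O)OC[C@H]1O[Si](C)(C)C(C)(C)C | intermediate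
24 | 3,19:3′,19′-di-O-isopropylidene derivative of the target (12′S) | C=C1CC[C@@H]2[C@]3(C)COC(C)(C)O[C@@H]3CC[C@@]2(C)[C@@H]1C/C=C(\CC(=O)[C@@H](C[C@@H]1C(=C)CC[C@@H]2[C@]3(C)COC(C)(C)O[C@@H]3CC[C@]21C)C1=CCOC1=O)C(=O)OC | intermediate
25 | CNP0330094.1 | C=C1CC[C@@H]2[C@](C)(CO)[C@H](O)CC[C@@]2(C)[C@@H]1C/C=C(\CC(=O)[C@@H](C[C@@H]1C(=C)CC[C@@H]2[C@](C)(CO)[C@H](O)CC[C@]21C)C1=CCOC1=O)C(=O)OC | target

**Totals**
Total step count: 16. Longest linear sequence: 13 steps (1 → 13 in nine steps, then steps 10, 11, 15, 16; the lactone branch via steps 13, 14 is equally long).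

**Three steps most likely to fail**

Step 7 (bicyclisation of the free epoxy diol). The aluminium alkoxides may divert the epoxide opening or the allylsilane may be lost before ring closure. The fallback replaces in-situ masking by covalent protection and sets out from 10: both hydroxyls are silylated (Et3SiCl, imidazole) to the bis(triethylsilyl) ether F1; F1 is cyclised with SnCl4 in CH2Cl2 at −90 °C, the established protected-substrate form of this cascade, to the bicyclic bis(triethylsilyl) ether F2 (free 3-OH); HF·pyridine removes both silyl groups and the route is rejoined at triol 11.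

Step 15 (carbene-catalysed union). The β-substituted lactone may be too poor an acceptor, or aldehyde 17 may isomerise into conjugation. The fallback swaps the acyl anion for a nitronate and sets out from 23 and 13: nitromethane/DBU adds to 23 with loss of silanolate to give the 12′-(nitromethyl) butenolide F3 (C12′ epimers separated here); in parallel 13 and methyl acrylate (DABCO) give the Baylis–Hillman alcohol F4, acetylated (Ac2O, pyridine) to the acetate F5; the nitronate of F3 (K2CO3, MeCN) displaces the acetate of F5 by conjugate addition–elimination (SN2′) to give the E-alkylidene secondary nitro compound F6; a reductive Nef reaction (TiCl3, NH4OAc buffer) turns the nitro carbon into the C15 ketone and the route is rejoined at 24.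

Step 5 (silylmethyl carbocupration and oxirane trapping). Transfer of the Me3SiCH2 group to a substituted alkyne, or the epoxide opening by the alkenylcopper, may be sluggish. The fallback abandons the allylsilane terminator for an enol-ether terminator with late methylenation and sets out from 7: the dilithio derivative of 7 (n-BuLi, 2 equiv) opens oxirane (BF3·OEt2) to the alkyne diol F7; Sharpless epoxidation (Ti(OiPr)4, L-(+)-diethyl tartrate, tBuOOH) gives the (2S,3R)-epoxy alkyne diol F8; Ph3PAuNTf2 (2 mol%) cyclises the homopropargylic alcohol 5-endo to the 2-alkyl-4,5-dihydrofuran F9; MeAlCl2 then triggers the same epoxide-initiated bicyclisation, now ended by the cyclic enol ether, and aqueous work-up gives the C8 ketone triol F10 (C9 side chain equatorial after equilibration); excess Ph3P=CH2 installs the exocyclic methylene and the route is rejoined at triol 11.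

**Further compounds**
F1 | step 7 | bis(triethylsilyl) ether of 10 | CC[Si](CC)(CC)OC[C@]1(C)O[C@@H]1CC/C(C)=C/CC/C(C[Si](C)(C)C)=C/CCO[Si](CC)(CC)CC
F2 | step 7 | 12,19-bis(triethylsilyl) ether of 11 | C=C1CC[C@@H]2[C@](C)(CO[Si](CC)(CC)CC)[C@H](O)CC[C@@]2(C)[C@@H]1CCO[Si](CC)(CC)CC
F3 | step 15 | 3-[(2S)-1-nitro-3-(core)propan-2-yl]furan-2(5H)-one | C=C1CC[C@@H]2[C@]3(C)COC(C)(C)O[C@@H]3CC[C@@]2(C)[C@@H]1C[C@H](C[N+](=O)[O-])C1=CCOC1=O
F4 | step 15 | methyl 3-hydroxy-2-methylidene-4-(core)butanoate (mixture at C3) | C=C1CC[C@@H]2[C@]3(C)COC(C)(C)O[C@@H]3CC[C@@]2(C)[C@@H]1CC(O)C(=C)C(=O)OC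
F5 | step 15 | methyl 3-acetoxy-2-methylidene-4-(core)butanoate | C=C1CC[C@@H]2[C@]3(C)COC(C)(C)O[C@@H]3CC[C@@]2(C)[C@@H]1CC(OC(C)=O)C(=C)C(=O)OC
F6 | step 15 | 15-nitro analogue of 24 (C15 CH–NO2 in place of C=O, mixture at C15) | C=C1CC[C@@H]2[C@]3(C)COC(C)(C)O[C@@H]3CC[C@@]2(C)[C@@H]1C/C=C(\CC([N+](=O)[O-])[C@@H](C[C@@H]1C(=C)CC[C@@H]2[C@]3(C)COC(C)(C)O[C@@H]3CC[C@]21C)C1=CCOC1=O)C(=O)OC
F7 | step 5 | (2Z,6E)-2,6-dimethyltrideca-2,6-dien-10-yne-1,13-diol | OC/C(C)=C\CC/C(C)=C/CCC#CCCO
F8 | step 5 | [(2S,3R)-3-[(3E)-10-hydroxy-3-methyldec-3-en-7-yn-1-yl]-2-methyloxiran-2-yl]methanol | OC[C@]1(C)O[C@@H]1CC/C(C)=C/CCC#CCCO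
F9 | step 5 | [(2S,3R)-3-[(3E)-6-(4,5-dihydrofuran-2-yl)-3-methylhex-3-en-1-yl]-2-methyloxiran-2-yl]methanol | OC[C@]1(C)O[C@@H]1CC/C(C)=C/CCC1=CCCO1
F10 | step 5 | C8 ketone analogue of 11 (C=O in place of C=CH2) | O=C1CC[C@@H]2[C@](C)(CO)[C@H](O)CC[C@@]2(C)[C@@H]1CCO
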